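**Retrosynthetic overview**

1. The strategy rests on the dihydrofuran ring of the benzofuran half: O1, C2 and C3, fused at C3a/C7a to the resorcinol-derived ring, with the three-carbon carbinol unit on C2. C3, C2 and that side unit are one isoprene molecule bridging a resorcinol oxygen and its ortho ring carbon.
2. Endgame disconnection: the C(=O)–CH2 bond. The ketone carbon is the C5 aldehyde masked as a lithiated 1,3-dithiane; the CH2–CH(OH)Ar unit is an (R)-aryloxirane of the chroman half, opened at CH2 so that the benzylic C–O bond is never broken.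
3. Benzofuran half: enantioselective palladium-catalysed annulation of isoprene onto 4-iodoresorcinol (forms O1–C2 and C3–C3a), then hydration of the isopropenyl group, C5 formylation, O-benzylation and dithiane formation.
4. Chroman half: C6 chloroacetylation of 2,2-dimethylchroman, asymmetric transfer hydrogenation, oxirane closure.
5. Ring order: the dihydrofuran ring (step 1) is the only skeletal ring built; the chroman ring is bought; the dithiane and oxirane rings are temporary; the benzyl group leaves last by neutral hydrogenolysis.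

Key step: step 1

Assumption: 2,2-dimethylchroman is bought as a catalogue compound, and in steps 1 and 7 the ligand or catalyst antipode used is the one that leads to the configuration drawn.

**Route**

Step 1
Reactants: 1 4-iodoresorcinol; 2 isoprene
Product: 3 (S)-2-(prop-1-en-2-yl)-2,3-dihydrobenzofuran-6-ol
Conditions: Pd2(dba)3 (2.5 mol %), chiral sulfinamide–monophosphine ligand L* (10 mol %), NaOPh (2 equiv), isoprene (5 equiv), toluene/THF, 60 °C, sealed tube
Reagents that add atoms: none
Why: Larock-type heteroannulation run as an enantioselective Heck/Tsuji–Trost cascade: zerovalent palladium inserts into the C–I bond of 1, the arylpalladium iodide carbopalladates the monosubstituted double bond of isoprene at its CH2 end (aryl–C3 bond), and the resulting η3-allylpalladium is captured by the ortho phenoxide at the allyl carbon next to the new benzylic CH2 (O1–C2 bond). The closest known reaction type is the palladium-catalysed annulation of 1,3-dienes with ortho-halophenols, which with isoprene leads to 2-isopropenyl-2,3-dihydrobenzofurans and which chiral phosphine ligands render enantioselective. The dihydrofuran ring closes in a 5-exo mode, the remaining C=C ending outside the ring as the isopropenyl group; attack at the far allyl terminus would need a seven-membered ring and is not expected. The one new stereocentre, C2, is set by the ligand: the two diastereomeric allyl complexes interconvert by π–σ–π isomerisation through the unsubstituted CH2 terminus and the ligand decides which one undergoes C–O bond formation. The step needs arylation of the vinyl rather than the 1,1-disubstituted alkene of isoprene, which the lower steric demand of the vinyl group secures, and cyclisation through the hydroxyl ortho to iodine only, which geometry secures because the para hydroxyl cannot reach the allyl unit and stays as the future C6–OH. The second phenol should be tolerated because phenoxide is itself the base and any intermolecular O-allylation is reversible under zerovalent palladium.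

Step 2
Reactants: 3 (S)-2-(prop-1-en-2-yl)-2,3-dihydrobenzofuran-6-ol
Product: 4 (S)-2-(2-hydroxypropan-2-yl)-2,3-dihydrobenzofuran-6-ol
Conditions: Co(acac)2 (20 mol %), PhSiH3 (2.5 equiv), O2 (1 atm), THF, rt
Reagents that add atoms: dioxygen, O=O
Why: Mukaiyama hydration, in which hydrogen-atom transfer from a cobalt hydride to the terminal CH2 gives the tertiary radical that is trapped by O2 and reduced by the silane to the Markovnikov tertiary alcohol; C2 is not involved and keeps its configuration.

Step 3
Reactants: 4 (S)-2-(2-hydroxypropan-2-yl)-2,3-dihydrobenzofuran-6-ol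
Product: 6 (S)-6-hydroxy-2-(2-hydroxypropan-2-yl)-2,3-dihydrobenzofuran-5-carbaldehyde, via salicyl alcohol 5 (not isolated)
Conditions: MgCl2 (2 equiv), Et3N (4 equiv), (CH2O)n (6 equiv), MeCN, reflux; cold dilute HCl work-up
Reagents that add atoms: paraformaldehyde (as formaldehyde), C=O
Why: Casnati–Skattebøl ortho-formylation, in which the magnesium phenoxide delivers formaldehyde to an ortho carbon and the resulting salicyl alcohol is oxidised in the flask by hydride transfer to a second formaldehyde; C5 should be preferred over C7, which lies between two oxygens and is more hindered, as is usual for 3-alkoxyphenols.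

Step 4
Reactants: 6 (S)-6-hydroxy-2-(2-hydroxypropan-2-yl)-2,3-dihydrobenzofuran-5-carbaldehyde
Product: 7 (S)-6-(benzyloxy)-2-(2-hydroxypropan-2-yl)-2,3-dihydrobenzofuran-5-carbaldehyde
Conditions: BnBr (1.2 equiv), K2CO3 (2 equiv), DMF, rt to 40 °C
Reagents that add atoms: benzyl bromide, BrCc1ccccc1
Why: Williamson etherification of the acidic phenol only, since K2CO3 does not deprotonate the tertiary alcohol; benzyl is chosen because it tolerates n-BuLi and is removed at the end without acid or base.

Step 5
Reactants: 7 (S)-6-(benzyloxy)-2-(2-hydroxypropan-2-yl)-2,3-dihydrobenzofuran-5-carbaldehyde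
Product: 8 2-[(S)-6-(benzyloxy)-5-(1,3-dithian-2-yl)-2,3-dihydrobenzofuran-2-yl]propan-2-ol
Conditions: HS(CH2)3SH (1.2 equiv), I2 (10 mol %), CH2Cl2, rt
Reagents that add atoms: propane-1,3-dithiol, SCCCS
Why: Thioacetalisation of the aryl aldehyde (Corey–Seebach dithiane formation) under mild iodine catalysis, chosen over strong Lewis acids to spare the tertiary alcohol and the benzyl ether.

Step 6
Reactants: 9 2,2-dimethylchroman; 10 chloroacetyl chloride
Product: 11 2-chloro-1-(2,2-dimethylchroman-6-yl)ethan-1-one
Conditions: AlCl3 (1.1 equiv), CH2Cl2, 0 °C (acid chloride and AlCl3 premixed, then 9)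
Reagents that add atoms: none
Why: Friedel–Crafts acylation at C6, para to the ring oxygen and the least hindered activated position; the preformed acylium complex at 0 °C should react before the tertiary alkyl aryl ether can be cleaved.

Step 7
Reactants: 11 2-chloro-1-(2,2-dimethylchroman-6-yl)ethan-1-one
Product: 12 (R)-2-chloro-1-(2,2-dimethylchroman-6-yl)ethan-1-ol
Conditions: RuCl[(S,S)-TsDPEN](p-cymene) (1 mol %), HCO2H/Et3N (5:2), EtOAc, rt
Reagents that add atoms: none
Why: Noyori–Ikariya asymmetric transfer hydrogenation of an aryl chloromethyl ketone, in which the (S,S)-catalyst should deliver hydride to the face that gives (S)-1-arylethanols from aryl methyl ketones, which for the CH2Cl analogue is the (R)-chlorohydrin because CH2Cl outranks aryl; this sets the carbinol stereocentre of the target.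

Step 8
Reactants: 12 (R)-2-chloro-1-(2,2-dimethylchroman-6-yl)ethan-1-ol
Product: 13 (R)-2-(2,2-dimethylchroman-6-yl)oxirane
Conditions: KOt-Bu (1.1 equiv), THF, 0 °C; non-aqueous work-up, used at once
Reagents that add atoms: none
Why: Intramolecular Williamson closure at the primary chloride, which leaves the benzylic C–O bond intact so (R) is retained; aprotic conditions avoid solvolysis of the electron-rich aryl oxirane.

Step 9
Reactants: 8 2-[(S)-6-(benzyloxy)-5-(1,3-dithian-2-yl)-2,3-dihydrobenzofuran-2-yl]propan-2-ol; 13 (R)-2-(2,2-dimethylchroman-6-yl)oxirane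
Product: 15 (S)-2-{2-[(S)-6-(benzyloxy)-2-(2-hydroxypropan-2-yl)-2,3-dihydrobenzofuran-5-yl]-1,3-dithian-2-yl}-1-(2,2-dimethylchroman-6-yl)ethan-1-ol, via dilithiated dithiane 14 (not isolated)
Conditions: n-BuLi (2.1 equiv), THF, −78 to −20 °C; then 13 (1.2 equiv), DMPU, −78 to 0 °C; H2O
Reagents that add atoms: none
Why: Corey–Seebach umpolung, in which the first equivalent of n-BuLi forms the tertiary lithium alkoxide and the second the 2-aryl-2-lithio-1,3-dithiane, which opens the monosubstituted oxirane by SN2 attack at the unhindered CH2 while DMPU loosens the lithium ion pair and so disfavours lithium-assisted benzylic opening; the benzylic C–O bond is not broken, so (R)-13 gives the (S)-carbinol by a change of descriptor only.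

Step 10
Reactants: 15 (S)-2-{2-[(S)-6-(benzyloxy)-2-(2-hydroxypropan-2-yl)-2,3-dihydrobenzofuran-5-yl]-1,3-dithian-2-yl}-1-(2,2-dimethylchroman-6-yl)ethan-1-ol
Product: 16 (S)-1-[(S)-6-(benzyloxy)-2-(2-hydroxypropan-2-yl)-2,3-dihydrobenzofuran-5-yl]-3-(2,2-dimethylchroman-6-yl)-3-hydroxypropan-1-one
Conditions: MeI (10 equiv), CaCO3 (5 equiv), MeCN/H2O (9:1), 45 °C, dark
Reagents that add atoms: water, O
Why: Alkylative dithiane hydrolysis, in which S-methylation opens the dithiane to a thionium ion that water traps; the medium is buffered and free of oxidants and thiophilic metals, so the electron-rich rings, the acid-labile benzylic alcohol and the β-hydroxy ketone should survive.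

Step 11
Reactants: 16 (S)-1-[(S)-6-(benzyloxy)-2-(2-hydroxypropan-2-yl)-2,3-dihydrobenzofuran-5-yl]-3-(2,2-dimethylchroman-6-yl)-3-hydroxypropan-1-one
Product: 17 (S)-3-(2,2-dimethylchroman-6-yl)-3-hydroxy-1-[(S)-6-hydroxy-2-(2-hydroxypropan-2-yl)-2,3-dihydrobenzofuran-5-yl]propan-1-one
Conditions: H2 (1 atm), 10% Pd/C, EtOAc, rt, stopped when 16 is consumed
Reagents that add atoms: none
Why: Hydrogenolysis of the aryl benzyl ether, which on palladium under neutral conditions should be much faster than C–O hydrogenolysis of the secondary benzylic alcohol or reduction of the ketone; the absence of acid and base avoids dehydration, racemisation and retro-aldol cleavage of the β-hydroxy ketone.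

**Compound list**

1 | 4-iodoresorcinol | Oc1ccc(I)c(O)c1 | starting material
2 | isoprene | C=CC(C)=C | starting material
3 | (S)-2-(prop-1-en-2-yl)-2,3-dihydrobenzofuran-6-ol | Oc1ccc2c(c1)O[C@H](C(C)=C)C2 | intermediate
4 | (S)-2-(2-hydroxypropan-2-yl)-2,3-dihydrobenzofuran-6-ol | Oc1ccc2c(c1)O[C@H](C(C)(C)O)C2 | intermediate
5 | (S)-5-(hydroxymethyl)-2-(2-hydroxypropan-2-yl)-2,3-dihydrobenzofuran-6-ol, salicyl alcohol formed as its magnesium phenoxide (not isolated) | OCc1cc2c(cc1O)O[C@H](C(C)(C)O)C2 | intermediate
6 | (S)-6-hydroxy-2-(2-hydroxypropan-2-yl)-2,3-dihydrobenzofuran-5-carbaldehyde | O=Cc1cc2c(cc1O)O[C@H](C(C)(C)O)C2 | intermediate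
7 | (S)-6-(benzyloxy)-2-(2-hydroxypropan-2-yl)-2,3-dihydrobenzofuran-5-carbaldehyde | O=Cc1cc2c(cc1OCc3ccccc3)O[C@H](C(C)(C)O)C2 | intermediate
8 | 2-[(S)-6-(benzyloxy)-5-(1,3-dithian-2-yl)-2,3-dihydrobenzofuran-2-yl]propan-2-ol | S1CCCSC1c1cc2c(cc1OCc3ccccc3)O[C@H](C(C)(C)O)C2 | intermediate
9 | 2,2-dimethylchroman | CC1(C)CCc2ccccc2O1 | starting material
10 | chloroacetyl chloride | ClCC(Cl)=O | starting material
11 | 2-chloro-1-(2,2-dimethylchroman-6-yl)ethan-1-one | CC1(C)CCc2cc(C(=O)CCl)ccc2O1 | intermediate
12 | (R)-2-chloro-1-(2,2-dimethylchroman-6-yl)ethan-1-ol | CC1(C)CCc2cc([C@@H](O)CCl)ccc2O1 | intermediate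
13 | (R)-2-(2,2-dimethylchroman-6-yl)oxirane | CC1(C)CCc2cc([C@@H]3CO3)ccc2O1 | intermediate
14 | dilithiated dithiane: lithium alkoxide of 8 lithiated at dithiane C2 (not isolated) | [Li]C1(SCCCS1)c1cc2c(cc1OCc3ccccc3)O[C@H](C(C)(C)O[Li])C2 | intermediate
15 | (S)-2-{2-[(S)-6-(benzyloxy)-2-(2-hydroxypropan-2-yl)-2,3-dihydrobenzofuran-5-yl]-1,3-dithian-2-yl}-1-(2,2-dimethylchroman-6-yl)ethan-1-ol | CC1(C)CCc2cc([C@@H](O)CC3(SCCCS3)c3cc4c(cc3OCc5ccccc5)O[C@H](C(C)(C)O)C4)ccc2O1 | intermediate
16 | (S)-1-[(S)-6-(benzyloxy)-2-(2-hydroxypropan-2-yl)-2,3-dihydrobenzofuran-5-yl]-3-(2,2-dimethylchroman-6-yl)-3-hydroxypropan-1-one | CC1(C)CCc2cc([C@@H](O)CC(=O)c3cc4c(cc3OCc5ccccc5)O[C@H](C(C)(C)O)C4)ccc2O1 | intermediate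
17 | (S)-3-(2,2-dimethylchroman-6-yl)-3-hydroxy-1-[(S)-6-hydroxy-2-(2-hydroxypropan-2-yl)-2,3-dihydrobenzofuran-5-yl]propan-1-one (CNP0419761.2) | CC1(C)CCc2cc([C@@H](O)CC(=O)c3cc4c(cc3O)O[C@H](C(C)(C)O)C4)ccc2O1 | target

**Step count**

Total steps: 11. Longest linear sequence: 8 steps (steps 1–5, then 9, 10 and 11); the oxirane branch (steps 6–8) joins at step 9.

**Steps most likely to fail**

Step 1. The ligand may induce too little asymmetry in the C–O bond-forming step, or oxidative addition may be slow and the catalyst deactivated because the doubly deprotonated, very electron-rich iodoresorcinol binds palladium or is oxidised. The fallback sets out from 1 and rejoins at 4, bypassing steps 1 and 2, and builds the ring by asymmetric epoxidation and phenoxide opening instead. Benzylation of 1 (BnBr, K2CO3, DMF) gives 2,4-bis(benzyloxy)-1-iodobenzene F1. Iodine–lithium exchange (n-BuLi, THF, −78 °C), transmetalation with CuBr·SMe2 and alkylation with prenyl bromide give 2,4-bis(benzyloxy)-1-(3-methylbut-2-en-1-yl)benzene F2. Shi epoxidation (fructose-derived ketone of the series that gives the (R)-oxirane, KHSO5, K2CO3 buffer, MeCN/dimethoxymethane/H2O, 0 °C) gives (R)-3-[2,4-bis(benzyloxy)benzyl]-2,2-dimethyloxirane F3. Hydrogenolysis (H2, Pd/C, EtOAc) frees (R)-4-[(3,3-dimethyloxiran-2-yl)methyl]benzene-1,3-diol F4, and K2CO3 in MeOH lets the ortho phenoxide open the oxirane at its secondary carbon (5-exo-tet, inversion) to give 4.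

Step 9. The dithiane anion may attack the benzylic rather than the terminal oxirane carbon, lithium may promote rearrangement of the electron-rich oxirane, or the alkoxide-bearing dithiane anion may form incompletely. The fallback sets out from 7 and 9 and rejoins at 16, bypassing steps 5 to 10, and sets the carbinol by conjugate borylation of a chalcone.
- MeMgBr (3 equiv, THF, 0 °C) on 7 gives 2-[(S)-6-(benzyloxy)-5-(1-hydroxyethyl)-2,3-dihydrobenzofuran-2-yl]propan-2-ol F5 (both epimers at the new carbinol).
- MnO2 (CH2Cl2) oxidises the benzylic alcohol to 1-[(S)-6-(benzyloxy)-2-(2-hydroxypropan-2-yl)-2,3-dihydrobenzofuran-5-yl]ethan-1-one F6.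
- Rieche formylation of 9 (Cl2CHOMe, SnCl4, CH2Cl2, 0 °C) gives 2,2-dimethylchroman-6-carbaldehyde F7.
- Claisen–Schmidt condensation of F6 with F7 (KOH, EtOH, rt) gives (E)-1-[(S)-6-(benzyloxy)-2-(2-hydroxypropan-2-yl)-2,3-dihydrobenzofuran-5-yl]-3-(2,2-dimethylchroman-6-yl)prop-2-en-1-one F8.
- Copper-catalysed enantioselective conjugate borylation (CuCl, NaOt-Bu, chiral bisphosphine of the Josiphos type in the antipode that gives (S), B2pin2, MeOH, THF) gives (S)-1-[(S)-6-(benzyloxy)-2-(2-hydroxypropan-2-yl)-2,3-dihydrobenzofuran-5-yl]-3-(2,2-dimethylchroman-6-yl)-3-(4,4,5,5-tetramethyl-1,3,2-dioxaborolan-2-yl)propan-1-one F9.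
- Oxidation of the C–B bond with NaBO3·4H2O (THF/H2O, retention) gives 16.

Step 2. The free phenol may lose a hydrogen atom or be oxidised under the cobalt/O2 radical conditions, diverting material into phenoxyl coupling, or the peroxide stage may be reduced incompletely. The fallback sets out from 3 and rejoins at 4 by an ionic two-step hydration. Epoxidation with mCPBA (NaHCO3, CH2Cl2, 0 °C) gives (2S)-2-(2-methyloxiran-2-yl)-2,3-dihydrobenzofuran-6-ol F10 (both epimers at the oxirane carbon). LiAlH4 (THF, 0 °C) then delivers hydride to the oxirane CH2, and both epimers converge on 4.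

Further compounds
F1 | step 1 | 2,4-bis(benzyloxy)-1-iodobenzene | Ic1ccc(OCc2ccccc2)cc1OCc1ccccc1
F2 | step 1 | 2,4-bis(benzyloxy)-1-(3-methylbut-2-en-1-yl)benzene | CC(C)=CCc1ccc(OCc2ccccc2)cc1OCc1ccccc1
F3 | step 1 | (R)-3-[2,4-bis(benzyloxy)benzyl]-2,2-dimethyloxirane | CC1(C)O[C@@H]1Cc1ccc(OCc2ccccc2)cc1OCc1ccccc1
F4 | step 1 | (R)-4-[(3,3-dimethyloxiran-2-yl)methyl]benzene-1,3-diol | CC1(C)O[C@@H]1Cc1ccc(O)cc1O
F5 | step 9 | 2-[(S)-6-(benzyloxy)-5-(1-hydroxyethyl)-2,3-dihydrobenzofuran-2-yl]propan-2-ol | CC(O)c1cc2c(cc1OCc3ccccc3)O[C@H](C(C)(C)O)C2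
F6 | step 9 | 1-[(S)-6-(benzyloxy)-2-(2-hydroxypropan-2-yl)-2,3-dihydrobenzofuran-5-yl]ethan-1-one | CC(=O)c1cc2c(cc1OCc3ccccc3)O[C@H](C(C)(C)O)C2
F7 | step 9 | 2,2-dimethylchroman-6-carbaldehyde | CC1(C)CCc2cc(C=O)ccc2O1
F8 | step 9 | (E)-1-[(S)-6-(benzyloxy)-2-(2-hydroxypropan-2-yl)-2,3-dihydrobenzofuran-5-yl]-3-(2,2-dimethylchroman-6-yl)prop-2-en-1-one | CC1(C)CCc2cc(/C=C/C(=O)c3cc4c(cc3OCc5ccccc5)O[C@H](C(C)(C)O)C4)ccc2O1
F9 | step 9 | (S)-1-[(S)-6-(benzyloxy)-2-(2-hydroxypropan-2-yl)-2,3-dihydrobenzofuran-5-yl]-3-(2,2-dimethylchroman-6-yl)-3-(4,4,5,5-tetramethyl-1,3,2-dioxaborolan-2-yl)propan-1-one | CC1(C)CCc2cc([C@@H](B3OC(C)(C)C(C)(C)O3)CC(=O)c3cc4c(cc3OCc5ccccc5)O[C@H](C(C)(C)O)C4)ccc2O1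
F10 | step 2 | (2S)-2-(2-methyloxiran-2-yl)-2,3-dihydrobenzofuran-6-ol | Oc1ccc2c(c1)O[C@H](C1(C)CO1)C2
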